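Ring A is a resorcylate: C1 bears the ester carbonyl, C2 and C4 bear oxygen and C6 bears the CH2 of the 2-oxoheptyl chain, exactly the pattern of a folded 3,5,7-trioxo ester. The route rests on disconnecting the ring A C1–C6 bond. An open-chain triketo acid that is already esterified to the C4 oxygen of ring B (compound 15) undergoes an intramolecular aldol condensation, chain C2 onto the C7 ketone, and aromatizes in the same operation, so ring A appears with the hindered depside ester already in place. In 15 the side-chain ketone is masked as a dioxolane and the ring B acid as a tert-butyl ester.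

Key step: step 9

Remark on the chemistry: the polycarbonyl compounds 11, 13, 14 and 15 are keto–enol mixtures and are written in their keto forms; carbinol 16 is a mixture of racemic diastereomers whose two sp3 centres vanish on aromatization, so its SMILES carries no configuration; the target has no stereocentre.

Step 1
Reactants: 1 2-methoxy-6-methylbenzoic acid; 2 1-iodobutane
Product: 3 2-methoxy-6-pentylbenzoic acid
Conditions: LiN(iPr)2 (2.2 equiv), THF, −78 → 0 °C; then 2, −78 °C → rt; aq. HCl
Reagents that add atoms: none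
Why: Two equivalents of amide base form the carboxylate/benzylic dianion (lateral lithiation directed by the ortho carboxylate), and its benzylic carbanion is alkylated by the primary iodide in an SN2 reaction, turning the methyl group into pentyl.

Step 2
Reactants: 3 2-methoxy-6-pentylbenzoic acid
Product: 4 tert-butyl 2-methoxy-6-pentylbenzoate
Conditions: tert-butyl 2,2,2-trichloroacetimidate, BF3·OEt2 (cat.), CH2Cl2/cyclohexane, rt
Reagents that add atoms: tert-butyl 2,2,2-trichloroacetimidate, CC(C)(C)OC(=N)C(Cl)(Cl)Cl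
Why: Acid-catalysed O-alkylation of the carboxylic acid by the trichloroacetimidate (tert-butyl cation transfer) makes the ester without any nucleophilic attack at the hindered 2,6-disubstituted carbonyl carbon.

Step 3
Reactants: 4 tert-butyl 2-methoxy-6-pentylbenzoate
Product: 6 tert-butyl 4-hydroxy-2-methoxy-6-pentylbenzoate, via pinacol arylboronate 5 (not isolated)
Conditions: [Ir(OMe)(cod)]2 (cat.), 4,4'-di-tert-butyl-2,2'-bipyridine, B2pin2 (1.0 equiv), THF, 80 °C; then KHSO5 (as Oxone, 2KHSO5·KHSO4·K2SO4), acetone/H2O, rt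
Reagents that add atoms: bis(pinacolato)diboron, CC1(C)OB(OC1(C)C)B1OC(C)(C)C(C)(C)O1 (boryl group of intermediate 5); potassium peroxymonosulfate, [K+].[O-]S(=O)(=O)OO (phenol oxygen of 6)
Why: Iridium-catalysed aromatic C–H borylation is sterically controlled and should select C4–H, the only ring hydrogen without an ortho substituent, after which oxidation of the C–B bond (aryl shift from boron to peroxide oxygen) gives the phenol in the same flask.

Step 4
Reactants: 7 ethyl 3-oxooctanoate
Product: 8 ethyl 2-(2-pentyl-1,3-dioxolan-2-yl)acetate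
Conditions: ethane-1,2-diol, p-TsOH (cat.), toluene, reflux, Dean–Stark
Reagents that add atoms: ethane-1,2-diol, OCCO
Why: Acid-catalysed ketalization with azeotropic removal of water protects the C3 ketone as a 1,3-dioxolane, so that the derived acid cannot decarboxylate and this carbonyl stays out of all later enolate chemistry.

Step 5
Reactants: 8 ethyl 2-(2-pentyl-1,3-dioxolan-2-yl)acetate
Product: 9 2-(2-pentyl-1,3-dioxolan-2-yl)acetic acid
Conditions: LiOH·H2O, THF/MeOH/H2O, rt; then cold dilute HCl to pH 4, 0 °C, extraction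
Reagents that add atoms: lithium hydroxide, [Li+].[OH-]
Why: Ester saponification (acyl–oxygen cleavage by hydroxide) leaves the base-stable ketal untouched, and acidification only to pH 4 in the cold frees the acid without opening the dioxolane.

Step 6
Reactants: 10 2,2,6-trimethyl-4H-1,3-dioxin-4-one
Product: 11 2,2-dimethyl-6-(2-oxopropyl)-4H-1,3-dioxin-4-one
Conditions: LiN(SiMe3)2, THF, −78 °C (enolate in twofold excess); AcCl, −78 °C; aq. NH4Cl
Reagents that add atoms: acetyl chloride, CC(=O)Cl
Why: The lithium dienolate of the dioxinone is C-acylated at its terminal carbon by the acid chloride (Claisen-type acylation), the excess enolate taking up the proton of the more acidic product.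

Step 7
Reactants: 11 2,2-dimethyl-6-(2-oxopropyl)-4H-1,3-dioxin-4-one; 9 2-(2-pentyl-1,3-dioxolan-2-yl)acetic acid
Product: 13 6-[2,4-dioxo-5-(2-pentyl-1,3-dioxolan-2-yl)pentyl]-2,2-dimethyl-4H-1,3-dioxin-4-one, via acyl imidazolide 12 (not isolated)
Conditions: 9, 1,1'-carbonyldiimidazole, THF, rt (gives 12); 11 (2 equiv), LiN(iPr)2 (4 equiv), THF, −78 °C; add 12, −78 → −30 °C; aq. NH4Cl, pH 5
Reagents that add atoms: 1,1'-carbonyldiimidazole, O=C(n1ccnc1)n1ccnc1 (imidazolyl group of intermediate 12 only; no atom of it remains in 13)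
Why: The acid is activated as its imidazolide and the 1,3-dianion of keto-dioxinone 11 reacts through its more basic terminal carbanion (the former acetyl methyl) in a Claisen-type C-acylation that should give the diketo-dioxinone.

Step 8
Reactants: 13 6-[2,4-dioxo-5-(2-pentyl-1,3-dioxolan-2-yl)pentyl]-2,2-dimethyl-4H-1,3-dioxin-4-one; 6 tert-butyl 4-hydroxy-2-methoxy-6-pentylbenzoate
Product: 15 tert-butyl 2-methoxy-6-pentyl-4-{[3,5,7-trioxo-8-(2-pentyl-1,3-dioxolan-2-yl)octanoyl]oxy}benzoate, via acylketene 14 (not isolated)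
Conditions: toluene, 110 °C, N2 sweep to remove acetone; evaporation; 15 used crude
Reagents that add atoms: none
Why: Heating triggers a retro-hetero-Diels–Alder loss of acetone from the dioxinone, and the resulting acylketene 14 is captured by the phenol oxygen of 6 (the usual dioxinone acylation of alcohols and phenols), so the depside ester is made from an unhindered ketene and not from a 2,6-disubstituted benzoic acid.

Step 9
Reactants: 15 tert-butyl 2-methoxy-6-pentyl-4-{[3,5,7-trioxo-8-(2-pentyl-1,3-dioxolan-2-yl)octanoyl]oxy}benzoate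
Product: 17 tert-butyl 4-({2,4-dihydroxy-6-[(2-pentyl-1,3-dioxolan-2-yl)methyl]benzoyl}oxy)-2-methoxy-6-pentylbenzoate, via aldol carbinol 16 (not isolated)
Conditions: Et3N (3 equiv), CH2Cl2, 0 °C → rt; pH 5 buffer wash
Reagents that add atoms: none
Why: Triethylamine reversibly enolizes the polyketone, and the C2 carbon, activated by both the aryl ester and the C3 ketone, adds to the C7 ketone to give carbinol 16; loss of water from C7 and enolization of the C3 and C5 carbonyls then deliver the aromatic 2,4-dihydroxybenzoate, so the C1–C6 bond of ring A and the ring itself arise in one operation driven by aromatization. The closest known reaction type is the base-mediated aldol aromatization of 3,5,7-triketo esters obtained from diketo-dioxinones, the laboratory version of the polyketide folding that leads to resorcylates. Ring A closes as a six-membered carbocycle in an aldol of the 6-(enolendo)-exo-trig type when the enolate is written through C3 (6-(enolexo)-exo-trig when written through the ester), allowed in either description. No stereocentre is created in the product, the two sp3 centres of 16 being erased on aromatization. The step needs the C2-to-C7 aldol to beat two closures that would expel the ring B phenol, namely attack of the C5 enol oxygen on the ester carbonyl (4-hydroxy-2-pyrone) and Claisen closure of C6 onto C1 (acylphloroglucinol), as well as aldol modes through C8 or a C9 carbonyl. A weak, non-nucleophilic amine in an aprotic solvent without alkoxide or chelating metal favours the reversible aldol that dehydration then locks, and the dioxolane leaves C8 singly activated and neopentyl-like and removes the fourth electrophilic carbonyl.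

Step 10
Reactants: 17 tert-butyl 4-({2,4-dihydroxy-6-[(2-pentyl-1,3-dioxolan-2-yl)methyl]benzoyl}oxy)-2-methoxy-6-pentylbenzoate
Product: 18 tert-butyl 4-({2,4-dimethoxy-6-[(2-pentyl-1,3-dioxolan-2-yl)methyl]benzoyl}oxy)-2-methoxy-6-pentylbenzoate
Conditions: MeI (excess), K2CO3, acetone, reflux
Reagents that add atoms: iodomethane, CI
Why: Williamson O-methylation of both phenoxides should proceed under carbonate conditions, the hydrogen-bonded C2 hydroxyl needing the excess reagent and warming, while the di-ortho-substituted depside carbonyl is shielded from nucleophiles and the ketal keeps the benzylic CH2 non-acidic.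

Step 11
Reactants: 18 tert-butyl 4-({2,4-dimethoxy-6-[(2-pentyl-1,3-dioxolan-2-yl)methyl]benzoyl}oxy)-2-methoxy-6-pentylbenzoate
Product: 19 4-{[2,4-dimethoxy-6-(2-oxoheptyl)benzoyl]oxy}-2-methoxy-6-pentylbenzoic acid (CNP0169128.0)
Conditions: CF3CO2H/CH2Cl2/H2O (10:10:1), 0 °C → rt; evaporation with toluene
Reagents that add atoms: water, O
Why: Aqueous acid hydrolyses the dioxolane to the ketone and cleaves the tert-butyl ester by alkyl–oxygen fission (the tert-butyl cation leaves as isobutene), while the aryl ester and the methyl ethers are inert to acid at room temperature.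

Compound list
1 | 2-methoxy-6-methylbenzoic acid | Cc1cccc(OC)c1C(=O)O | starting material
2 | 1-iodobutane | CCCCI | starting material
3 | 2-methoxy-6-pentylbenzoic acid | CCCCCc1cccc(OC)c1C(=O)O | intermediate
4 | tert-butyl 2-methoxy-6-pentylbenzoate | CCCCCc1cccc(OC)c1C(=O)OC(C)(C)C | intermediate
5 | tert-butyl 2-methoxy-6-pentyl-4-(4,4,5,5-tetramethyl-1,3,2-dioxaborolan-2-yl)benzoate | CCCCCc1cc(B2OC(C)(C)C(C)(C)O2)cc(OC)c1C(=O)OC(C)(C)C | intermediate (not isolated)
6 | tert-butyl 4-hydroxy-2-methoxy-6-pentylbenzoate | CCCCCc1cc(O)cc(OC)c1C(=O)OC(C)(C)C | intermediate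
7 | ethyl 3-oxooctanoate | CCCCCC(=O)CC(=O)OCC | starting material
8 | ethyl 2-(2-pentyl-1,3-dioxolan-2-yl)acetate | CCCCCC1(CC(=O)OCC)OCCO1 | intermediate
9 | 2-(2-pentyl-1,3-dioxolan-2-yl)acetic acid | CCCCCC1(CC(=O)O)OCCO1 | intermediate
10 | 2,2,6-trimethyl-4H-1,3-dioxin-4-one | CC1=CC(=O)OC(C)(C)O1 | starting material
11 | 2,2-dimethyl-6-(2-oxopropyl)-4H-1,3-dioxin-4-one | CC(=O)CC1=CC(=O)OC(C)(C)O1 | intermediate
12 | 1-(1H-imidazol-1-yl)-2-(2-pentyl-1,3-dioxolan-2-yl)ethan-1-one | CCCCCC1(CC(=O)n2ccnc2)OCCO1 | intermediate (not isolated)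
13 | 6-[2,4-dioxo-5-(2-pentyl-1,3-dioxolan-2-yl)pentyl]-2,2-dimethyl-4H-1,3-dioxin-4-one | CCCCCC1(CC(=O)CC(=O)CC2=CC(=O)OC(C)(C)O2)OCCO1 | intermediate
14 | 8-(2-pentyl-1,3-dioxolan-2-yl)oct-1-ene-1,3,5,7-tetrone (acylketene) | CCCCCC1(CC(=O)CC(=O)CC(=O)C=C=O)OCCO1 | intermediate (not isolated)
15 | tert-butyl 2-methoxy-6-pentyl-4-{[3,5,7-trioxo-8-(2-pentyl-1,3-dioxolan-2-yl)octanoyl]oxy}benzoate | CCCCCC1(CC(=O)CC(=O)CC(=O)CC(=O)Oc2cc(CCCCC)c(C(=O)OC(C)(C)C)c(OC)c2)OCCO1 | intermediate
16 | tert-butyl 4-[({2-hydroxy-4,6-dioxo-2-[(2-pentyl-1,3-dioxolan-2-yl)methyl]cyclohexyl}carbonyl)oxy]-2-methoxy-6-pentylbenzoate (racemic diastereomer mixture) | CCCCCC1(CC2(O)CC(=O)CC(=O)C2C(=O)Oc3cc(CCCCC)c(C(=O)OC(C)(C)C)c(OC)c3)OCCO1 | intermediate (not isolated)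
17 | tert-butyl 4-({2,4-dihydroxy-6-[(2-pentyl-1,3-dioxolan-2-yl)methyl]benzoyl}oxy)-2-methoxy-6-pentylbenzoate | CCCCCC1(Cc2cc(O)cc(O)c2C(=O)Oc2cc(CCCCC)c(C(=O)OC(C)(C)C)c(OC)c2)OCCO1 | intermediate
18 | tert-butyl 4-({2,4-dimethoxy-6-[(2-pentyl-1,3-dioxolan-2-yl)methyl]benzoyl}oxy)-2-methoxy-6-pentylbenzoate | CCCCCC1(Cc2cc(OC)cc(OC)c2C(=O)Oc2cc(CCCCC)c(C(=O)OC(C)(C)C)c(OC)c2)OCCO1 | intermediate
19 | 4-{[2,4-dimethoxy-6-(2-oxoheptyl)benzoyl]oxy}-2-methoxy-6-pentylbenzoic acid | CCCCCC(=O)Cc1cc(OC)cc(OC)c1C(=O)Oc1cc(CCCCC)c(C(=O)O)c(OC)c1 | target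

Total step count: 11
Longest linear sequence: 7 steps (1, 2, 3, 8, 9, 10, 11; the branch 4, 5, 7, 8, 9, 10, 11 is equally long)

Steps most likely to fail

Step 9. The closure may run through oxygen (the C5 enol oxygen attacking the ester carbonyl) or through C6 onto C1, and either pathway expels the ring B phenoxide instead of forming the C1–C6 bond. The fallback closes ring A before any aryl ester exists. It sets out from 13: triethylamine in CH2Cl2 should effect the same aldol aromatization onto C5 of the dioxinone and give 7-hydroxy-2,2-dimethyl-5-[(2-pentyl-1,3-dioxolan-2-yl)methyl]-4H-1,3-benzodioxin-4-one F1. Methylation (MeI, K2CO3, acetone) gives 7-methoxy-2,2-dimethyl-5-[(2-pentyl-1,3-dioxolan-2-yl)methyl]-4H-1,3-benzodioxin-4-one F2. Irradiation of F2 at about 300 nm in CH2Cl2 with phenol 6 releases acetone and an ortho-quinone ketene, whose capture by 6 should give tert-butyl 4-({2-hydroxy-4-methoxy-6-[(2-pentyl-1,3-dioxolan-2-yl)methyl]benzoyl}oxy)-2-methoxy-6-pentylbenzoate F3. Methylation of the remaining C2 hydroxyl (MeI, K2CO3, acetone) brings the sequence back to the route at 18.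

Step 8. The acylketene may be captured faster by its own C5 enol oxygen (closure to a 2-pyrone) than by the weakly nucleophilic, ester-deactivated phenol, so that intermolecular O-acylation of 6 stalls. The fallback captures the ketene with a primary alcohol and forms the depside by classical acylation. It sets out from 13: thermolysis in toluene with excess allyl alcohol should give prop-2-en-1-yl 3,5,7-trioxo-8-(2-pentyl-1,3-dioxolan-2-yl)octanoate F4, and triethylamine in CH2Cl2 should aromatize it to prop-2-en-1-yl 2,4-dihydroxy-6-[(2-pentyl-1,3-dioxolan-2-yl)methyl]benzoate F5. Methylation (MeI, K2CO3) gives prop-2-en-1-yl 2,4-dimethoxy-6-[(2-pentyl-1,3-dioxolan-2-yl)methyl]benzoate F6, and deallylation (Pd(PPh3)4 cat., morpholine, THF) gives 2,4-dimethoxy-6-[(2-pentyl-1,3-dioxolan-2-yl)methyl]benzoic acid F7. Under neutral conditions 1-chloro-N,N,2-trimethylprop-1-en-1-amine converts F7 into 2,4-dimethoxy-6-[(2-pentyl-1,3-dioxolan-2-yl)methyl]benzoyl chloride F8, which is used directly to acylate the sodium phenoxide of 6 (NaH, THF), coming back to the route at 18.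

Step 7. Proton transfer from the enolizable imidazolide to the dianion, followed by β-elimination that opens the dioxolane, or double acylation, may make the C-acylation inefficient. The fallback replaces the Claisen acylation by an aldol addition and an oxidation. It sets out from 8: reduction with iBu2AlH (CH2Cl2, −78 °C) should give 2-(2-pentyl-1,3-dioxolan-2-yl)acetaldehyde F9. The dianion of 11 (LiN(iPr)2, THF, −78 °C) adds to F9 to give racemic 6-[4-hydroxy-2-oxo-5-(2-pentyl-1,3-dioxolan-2-yl)pentyl]-2,2-dimethyl-4H-1,3-dioxin-4-one F10, and oxidation with Dess–Martin periodinane (NaHCO3, CH2Cl2) comes back to the route at 13.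

Further compounds
F1 | step 9 | 7-hydroxy-2,2-dimethyl-5-[(2-pentyl-1,3-dioxolan-2-yl)methyl]-4H-1,3-benzodioxin-4-one | CCCCCC1(Cc2cc(O)cc3OC(C)(C)OC(=O)c23)OCCO1
F2 | step 9 | 7-methoxy-2,2-dimethyl-5-[(2-pentyl-1,3-dioxolan-2-yl)methyl]-4H-1,3-benzodioxin-4-one | CCCCCC1(Cc2cc(OC)cc3OC(C)(C)OC(=O)c23)OCCO1
F3 | step 9 | tert-butyl 4-({2-hydroxy-4-methoxy-6-[(2-pentyl-1,3-dioxolan-2-yl)methyl]benzoyl}oxy)-2-methoxy-6-pentylbenzoate | CCCCCC1(Cc2cc(OC)cc(O)c2C(=O)Oc2cc(CCCCC)c(C(=O)OC(C)(C)C)c(OC)c2)OCCO1
F4 | step 8 | prop-2-en-1-yl 3,5,7-trioxo-8-(2-pentyl-1,3-dioxolan-2-yl)octanoate | CCCCCC1(CC(=O)CC(=O)CC(=O)CC(=O)OCC=C)OCCO1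
F5 | step 8 | prop-2-en-1-yl 2,4-dihydroxy-6-[(2-pentyl-1,3-dioxolan-2-yl)methyl]benzoate | CCCCCC1(Cc2cc(O)cc(O)c2C(=O)OCC=C)OCCO1
F6 | step 8 | prop-2-en-1-yl 2,4-dimethoxy-6-[(2-pentyl-1,3-dioxolan-2-yl)methyl]benzoate | CCCCCC1(Cc2cc(OC)cc(OC)c2C(=O)OCC=C)OCCO1
F7 | step 8 | 2,4-dimethoxy-6-[(2-pentyl-1,3-dioxolan-2-yl)methyl]benzoic acid | CCCCCC1(Cc2cc(OC)cc(OC)c2C(=O)O)OCCO1
F8 | step 8 | 2,4-dimethoxy-6-[(2-pentyl-1,3-dioxolan-2-yl)methyl]benzoyl chloride | CCCCCC1(Cc2cc(OC)cc(OC)c2C(=O)Cl)OCCO1
F9 | step 7 | 2-(2-pentyl-1,3-dioxolan-2-yl)acetaldehyde | CCCCCC1(CC=O)OCCO1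
F10 | step 7 | 6-[4-hydroxy-2-oxo-5-(2-pentyl-1,3-dioxolan-2-yl)pentyl]-2,2-dimethyl-4H-1,3-dioxin-4-one (racemic) | CCCCCC1(CC(O)CC(=O)CC2=CC(=O)OC(C)(C)O2)OCCO1
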